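Ring A of the chroman (C4a, C5, C6, C7, C8, C8a) carries oxygen on C5, C7 and C8a and the cinnamoyl carbon on C8, the alternating pattern of a folded tetraketide. Everything rests on cutting C8–C8a. A 4-hydroxy-2-pyrone that bears the prenyl group on C3 and a 4-aryl-2-oxobut-3-enyl chain on C6 holds all ring carbons. Magnesium methoxide unlocks its lactone, and a Claisen condensation then closes the benzene ring. This gives the C-prenylated, C-acylated phloroglucinol in one operation with the C4a–C4 bond already in place. Differentiation of the three phenols, an (S)-selective prenyl epoxidation and a 6-endo closure through the C8a oxygen finish the target.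

Key step: step 4

Remark on numbering: from compound 9 on, ring A positions are named by the chroman numbering of the target. C8a–OH lies between the acyl and prenyl carbons, C5–OH is para to the acyl group, and C7–OH is the other ortho phenol.
Remark on configuration: C3 of the target is (S). The C3–O bond made in step 7 is never broken afterwards, so an (S)-epoxide is required. This calls for the L-fructose-derived enantiomer of the Shi ketone, because the common D-fructose ketone gives (R)-epoxides from alkenes of the type RCH2CH=CMe2.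
Assumption: compounds 1 and 2 and the L-fructose-derived Shi ketone are taken as purchasable.

Step 1
Reactants: 1 4-(methoxymethoxy)benzaldehyde; 2 diethyl {2-[methoxy(methyl)amino]-2-oxoethyl}phosphonate
Product: 3 (E)-N-methoxy-3-[4-(methoxymethoxy)phenyl]-N-methylprop-2-enamide
Conditions: LiCl, DBU, MeCN, rt
Reagents that add atoms: none
Why: In this Masamune–Roush variant of the Horner–Wadsworth–Emmons olefination the stabilised phosphonoacetamide anion adds reversibly to the aldehyde and should give the (E)-enamide, and the mild base leaves the MOM acetal untouched.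

Step 2
Reactants: 4 4-hydroxy-6-methyl-2H-pyran-2-one; 5 3-methylbut-2-enyl acetate (prenyl acetate)
Product: 6 4-hydroxy-6-methyl-3-(3-methylbut-2-enyl)-2H-pyran-2-one
Conditions: Pd(PPh3)4 (5 mol%), Et3N, THF, 60 °C, slight excess of 4
Reagents that add atoms: none
Why: This Tsuji–Trost allylation is known for this very acidic pyrone: any O-prenyl ether is re-ionised by zerovalent palladium, so material drains to the C3–C product, and the soft nucleophile takes the unsubstituted terminus of the 1,1-dimethyl-π-allyl ligand to give the linear prenyl group.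

Step 3
Reactants: 6 4-hydroxy-6-methyl-3-(3-methylbut-2-enyl)-2H-pyran-2-one; 3 (E)-N-methoxy-3-[4-(methoxymethoxy)phenyl]-N-methylprop-2-enamide
Product: 7 4-hydroxy-6-{(E)-4-[4-(methoxymethoxy)phenyl]-2-oxobut-3-enyl}-3-(3-methylbut-2-enyl)-2H-pyran-2-one
Conditions: LiN(iPr)2 (2.2 equiv. per 6), THF, −78 °C; then 3 (0.85 equiv.), −78 to −30 °C; cold 1 M HCl quench
Reagents that add atoms: none
Why: In this Weinreb ketone synthesis with the O,C-dianion of a 4-hydroxy-6-methyl-2-pyrone the second deprotonation takes place at the vinylogous C6 methyl group, this most basic site attacks the poorly Michael-accepting enamide at its carbonyl carbon, and the chelated tetrahedral adduct lasts until the quench, so neither over-addition nor proton transfer from the acidic product interferes.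

Step 4
Reactants: 7 4-hydroxy-6-{(E)-4-[4-(methoxymethoxy)phenyl]-2-oxobut-3-enyl}-3-(3-methylbut-2-enyl)-2H-pyran-2-one
Product: 9 (E)-3-[4-(methoxymethoxy)phenyl]-1-[2,4,6-trihydroxy-3-(3-methylbut-2-enyl)phenyl]prop-2-en-1-one, via open-chain methyl triketo ester 8 (not isolated)
Conditions: Mg(OMe)2 (5 equiv.), MeOH, reflux, argon; poured into ice-cold 1 M HCl and extracted at once
Reagents that add atoms: none
Why: The side-chain carbanion cannot attack C2 of the intact pyrone, since that would bridge C2 and C6 of a flat ring with a single carbon, so methoxide first adds to the lactone carbonyl and opens it to the magnesium-chelated triketo ester 8, in which the former ring oxygen is the enolate oxygen on chain C5. The carbanion at chain C6, flanked by the C5 and C7 carbonyl groups, then attacks the ester carbon C1 in a Dieckmann-type Claisen condensation (6-exo-trig at the ester C=O), methoxide leaves and the cyclohexanetrione enolises, which forms C8–C8a and closes ring A with the old ring oxygen as the C7 phenol. The closest known reaction is the magnesium methoxide recyclisation of 6-(2-oxoalkyl)-4-hydroxy-2-pyrones such as tetraacetic acid lactone to acylphloroglucinols. No stereocentre is created. The step needs Claisen closure in preference to aldol closure of chain C2 onto C7: magnesium holds the 1,3-dicarbonyl units as chelates that favour C-acylation, and the prenyl group leaves chain C2 fully substituted after an aldol addition, so that adduct cannot dehydrate to a resorcylate and reverts, while only the Claisen product aromatises. The enone is shielded first within the diketonate and then within the phenolate chelate, and the cold acidic quench should keep the freed 2,6-dihydroxyaryl enone from closing to flavanones.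

Step 5
Reactants: 9 (E)-3-[4-(methoxymethoxy)phenyl]-1-[2,4,6-trihydroxy-3-(3-methylbut-2-enyl)phenyl]prop-2-en-1-one
Product: 10 (E)-1-[2-hydroxy-4,6-bis(methoxymethoxy)-3-(3-methylbut-2-enyl)phenyl]-3-[4-(methoxymethoxy)phenyl]prop-2-en-1-one
Conditions: MOMCl (2.2 equiv.), iPr2NEt (3 equiv.), CH2Cl2, 0 °C, crude 9 used directly
Reagents that add atoms: chloromethyl methyl ether (MOMCl), COCCl
Why: In this O-alkylation under amine base the most acidic, non-chelated C5–OH reacts first, and of the two ortho phenols the open C7–OH should react well before the C8a–OH, which is wedged between the acyl and prenyl groups and keeps the hydrogen bond to the carbonyl.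

Step 6
Reactants: 10 (E)-1-[2-hydroxy-4,6-bis(methoxymethoxy)-3-(3-methylbut-2-enyl)phenyl]-3-[4-(methoxymethoxy)phenyl]prop-2-en-1-one
Product: 11 (E)-1-[2-(tert-butyldimethylsilyloxy)-4,6-bis(methoxymethoxy)-3-(3-methylbut-2-enyl)phenyl]-3-[4-(methoxymethoxy)phenyl]prop-2-en-1-one
Conditions: TBSOTf (1.3 equiv.), 2,6-lutidine (2 equiv.), CH2Cl2, −20 to 0 °C
Reagents that add atoms: tert-butyldimethylsilyl trifluoromethanesulfonate (TBSOTf), CC(C)(C)[Si](C)(C)OS(=O)(=O)C(F)(F)F
Why: A silyl triflate with a hindered pyridine base silylates even a chelated, flanked phenol without forming a free phenoxide, and this mask is needed because a free C8a–OH at the pH of step 7 would add to the enone or open the new epoxide in the 5-exo mode.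

Step 7
Reactants: 11 (E)-1-[2-(tert-butyldimethylsilyloxy)-4,6-bis(methoxymethoxy)-3-(3-methylbut-2-enyl)phenyl]-3-[4-(methoxymethoxy)phenyl]prop-2-en-1-one
Product: 12 (E)-1-[2-(tert-butyldimethylsilyloxy)-3-{[(2S)-3,3-dimethyloxiran-2-yl]methyl}-4,6-bis(methoxymethoxy)phenyl]-3-[4-(methoxymethoxy)phenyl]prop-2-en-1-one
Conditions: 1,2:4,5-di-O-isopropylidene-β-L-erythro-2,3-hexodiulo-2,6-pyranose (L-fructose-derived Shi ketone, 30 mol%), Oxone (2KHSO5·KHSO4·K2SO4), K2CO3, Bu4NHSO4 (cat.), MeCN–CH2(OMe)2, aq. Na2B4O7/Na2EDTA buffer (pH about 10.5), 0 °C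
Reagents that add atoms: potassium peroxymonosulfate (KHSO5, active part of Oxone), [K+].[O-]S(=O)(=O)OO
Why: In this Shi epoxidation the electrophilic chiral dioxirane should select the electron-rich trisubstituted prenyl alkene over the electron-poor enone, and the spiro transition state of the L-fructose-derived ketone delivers oxygen to the face that sets the (S) configuration at the future C3.

Step 8
Reactants: 12 (E)-1-[2-(tert-butyldimethylsilyloxy)-3-{[(2S)-3,3-dimethyloxiran-2-yl]methyl}-4,6-bis(methoxymethoxy)phenyl]-3-[4-(methoxymethoxy)phenyl]prop-2-en-1-one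
Product: 14 (E)-1-[(3S)-3-hydroxy-5,7-bis(methoxymethoxy)-2,2-dimethylchroman-8-yl]-3-[4-(methoxymethoxy)phenyl]prop-2-en-1-one, via free epoxy phenol 13 (not isolated)
Conditions: Bu4NF/AcOH (1:1, 1.2 equiv.), THF, 0 °C; aqueous wash, solvent switch; then camphorsulfonic acid (10 mol%), CH2Cl2, −20 to 0 °C
Reagents that add atoms: none
Why: Buffered fluoride frees the phenol as the neutral species, and the acid-catalysed opening of the trisubstituted epoxide by this weak, hydrogen-bonded nucleophile should pass through a loose, cation-like transition state at the tertiary carbon (6-endo-tet, Markovnikov), so the C3–O bond and its (S) configuration stay untouched, while the MOM group on O5 leaves the C8a oxygen as the only phenol able to close.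

Step 9
Reactants: 14 (E)-1-[(3S)-3-hydroxy-5,7-bis(methoxymethoxy)-2,2-dimethylchroman-8-yl]-3-[4-(methoxymethoxy)phenyl]prop-2-en-1-one
Product: 15 (E)-1-[(3S)-3,5,7-trihydroxy-2,2-dimethylchroman-8-yl]-3-(4-hydroxyphenyl)prop-2-en-1-one (target)
Conditions: HCl (1.25 M in MeOH), rt, stopped at full conversion
Reagents that add atoms: none
Why: Acid-catalysed acetal exchange with methanol removes the three aryl MOM groups, the tertiary alkyl aryl ether, the C3 carbinol and the enone tolerate dilute acid at room temperature, and the product has only one free phenol ortho to the acyl group, so it belongs to the 2'-hydroxy-6'-alkoxychalcone class that closes to flavanones only slowly under such conditions.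

Compound list
1 | 4-(methoxymethoxy)benzaldehyde | COCOc1ccc(C=O)cc1 | starting material
2 | diethyl {2-[methoxy(methyl)amino]-2-oxoethyl}phosphonate | CCOP(=O)(CC(=O)N(C)OC)OCC | starting material
3 | (E)-N-methoxy-3-[4-(methoxymethoxy)phenyl]-N-methylprop-2-enamide | COCOc1ccc(/C=C/C(=O)N(C)OC)cc1 | intermediate
4 | 4-hydroxy-6-methyl-2H-pyran-2-one | Cc1cc(O)cc(=O)o1 | starting material
5 | 3-methylbut-2-enyl acetate | CC(C)=CCOC(C)=O | starting material
6 | 4-hydroxy-6-methyl-3-(3-methylbut-2-enyl)-2H-pyran-2-one | Cc1cc(O)c(CC=C(C)C)c(=O)o1 | intermediate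
7 | 4-hydroxy-6-{(E)-4-[4-(methoxymethoxy)phenyl]-2-oxobut-3-enyl}-3-(3-methylbut-2-enyl)-2H-pyran-2-one | O=c1oc(CC(=O)/C=C/c2ccc(OCOC)cc2)cc(O)c1CC=C(C)C | intermediate
8 | methyl (E)-9-[4-(methoxymethoxy)phenyl]-2-(3-methylbut-2-enyl)-3,5,7-trioxonon-8-enoate (present as magnesium chelate) | COC(=O)C(CC=C(C)C)C(=O)CC(=O)CC(=O)/C=C/c1ccc(OCOC)cc1 | intermediate
9 | (E)-3-[4-(methoxymethoxy)phenyl]-1-[2,4,6-trihydroxy-3-(3-methylbut-2-enyl)phenyl]prop-2-en-1-one | O=C(/C=C/c1ccc(OCOC)cc1)c1c(O)cc(O)c(CC=C(C)C)c1O | intermediate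
10 | (E)-1-[2-hydroxy-4,6-bis(methoxymethoxy)-3-(3-methylbut-2-enyl)phenyl]-3-[4-(methoxymethoxy)phenyl]prop-2-en-1-one | O=C(/C=C/c1ccc(OCOC)cc1)c1c(OCOC)cc(OCOC)c(CC=C(C)C)c1O | intermediate
11 | (E)-1-[2-(tert-butyldimethylsilyloxy)-4,6-bis(methoxymethoxy)-3-(3-methylbut-2-enyl)phenyl]-3-[4-(methoxymethoxy)phenyl]prop-2-en-1-one | O=C(/C=C/c1ccc(OCOC)cc1)c1c(OCOC)cc(OCOC)c(CC=C(C)C)c1O[Si](C)(C)C(C)(C)C | intermediate
12 | (E)-1-[2-(tert-butyldimethylsilyloxy)-3-{[(2S)-3,3-dimethyloxiran-2-yl]methyl}-4,6-bis(methoxymethoxy)phenyl]-3-[4-(methoxymethoxy)phenyl]prop-2-en-1-one | O=C(/C=C/c1ccc(OCOC)cc1)c1c(OCOC)cc(OCOC)c(C[C@@H]2OC2(C)C)c1O[Si](C)(C)C(C)(C)C | intermediate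
13 | (E)-1-[3-{[(2S)-3,3-dimethyloxiran-2-yl]methyl}-2-hydroxy-4,6-bis(methoxymethoxy)phenyl]-3-[4-(methoxymethoxy)phenyl]prop-2-en-1-one | O=C(/C=C/c1ccc(OCOC)cc1)c1c(OCOC)cc(OCOC)c(C[C@@H]2OC2(C)C)c1O | intermediate
14 | (E)-1-[(3S)-3-hydroxy-5,7-bis(methoxymethoxy)-2,2-dimethylchroman-8-yl]-3-[4-(methoxymethoxy)phenyl]prop-2-en-1-one | CC1(C)Oc2c(c(OCOC)cc(OCOC)c2C(=O)/C=C/c2ccc(OCOC)cc2)C[C@@H]1O | intermediate
15 | (E)-1-[(3S)-3,5,7-trihydroxy-2,2-dimethylchroman-8-yl]-3-(4-hydroxyphenyl)prop-2-en-1-one | CC1(C)Oc2c(c(O)cc(O)c2C(=O)/C=C/c2ccc(O)cc2)C[C@@H]1O | target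

Total step count: 9. Longest linear sequence: 8 steps (steps 2 to 9, from 4).

Steps most likely to fail

Step 4. Several processes could divert the reaction. Methoxide may cleave the side chain by retro-Claisen reaction. Chain C4 of the opened ester may add to the enone. The ester may simply re-lactonise. The product may also drift to flavanones by oxa-Michael closure during the quench. The fallback sets out from 1 and returns at 10, and in it ring A is bought instead of built. Commercial 2',4',6'-trihydroxyacetophenone is C-prenylated with prenyl bromide and aqueous KOH to 3-prenylphloroacetophenone F1. MOMCl/iPr2NEt then caps the para phenol and the unhindered ortho phenol to give the bis-MOM acetophenone F2. A Claisen–Schmidt condensation of this ketone with aldehyde 1 (KOH, EtOH–H2O, rt) delivers 10. This detour also bypasses step 5.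

Step 8. Attack at the secondary epoxide carbon (5-exo, with inversion) may compete with the 6-endo mode. The neighbouring MOM oxygen may take part in the opening, or a hydride shift may turn the epoxide into a ketone. The fallback sets out from 10 and returns at 14. It fixes the six-membered ring before the oxygen is introduced. DDQ in refluxing toluene dehydrogenates the ortho-prenylphenol to a quinone methide, which closes by oxa-6π electrocyclisation to the 2,2-dimethylchromene F3. A Jacobsen–Katsuki epoxidation follows, using (S,S)-[N,N'-bis(3,5-di-tert-butylsalicylidene)-1,2-cyclohexanediaminato]manganese chloride, NaOCl and 4-phenylpyridine N-oxide in CH2Cl2 at 0 °C. It should give the (3S,4S)-epoxychroman F4. Ionic reduction with Et3SiH/BF3·OEt2 at −78 °C then replaces only the benzylic C4–O bond, whose cation is stabilised by the oxygens on C5, C7 and C8a. The C3–O bond stays in place, and the product is 14.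

Step 5. The second MOM group may land on the wrong ortho phenol, and the amine base may drive the 2,6-dihydroxyaryl enone to flavanones before both groups are on. The fallback sets out from 9 and returns at 15, and it needs no choice between the two ortho phenols. One equivalent of MOMCl caps only the acidic C5–OH to give the mono-protected ring A chalcone F5. TBSOTf/2,6-lutidine silylates both ortho phenols without phenoxide formation to the bis-silyl ether F6. The Shi epoxidation of step 7 gives the (S)-epoxide F7, and buffered fluoride frees the epoxy diphenol F8, in which only the C8a oxygen can reach the epoxide. Camphorsulfonic acid closes it to the C7-hydroxy chromanol F9, and methanolic HCl gives 15.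

Further compounds
F1 | step 4 | 1-[2,4,6-trihydroxy-3-(3-methylbut-2-enyl)phenyl]ethanone | CC(=O)c1c(O)cc(O)c(CC=C(C)C)c1O
F2 | step 4 | 1-[2-hydroxy-4,6-bis(methoxymethoxy)-3-(3-methylbut-2-enyl)phenyl]ethanone | CC(=O)c1c(OCOC)cc(OCOC)c(CC=C(C)C)c1O
F3 | step 8 | (E)-1-[5,7-bis(methoxymethoxy)-2,2-dimethyl-2H-chromen-8-yl]-3-[4-(methoxymethoxy)phenyl]prop-2-en-1-one | CC1(C)Oc2c(c(OCOC)cc(OCOC)c2C(=O)/C=C/c2ccc(OCOC)cc2)C=C1
F4 | step 8 | (E)-1-[(3S,4S)-3,4-epoxy-5,7-bis(methoxymethoxy)-2,2-dimethylchroman-8-yl]-3-[4-(methoxymethoxy)phenyl]prop-2-en-1-one | CC1(C)Oc2c(c(OCOC)cc(OCOC)c2C(=O)/C=C/c2ccc(OCOC)cc2)[C@@H]3O[C@@H]31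
F5 | step 5 | (E)-1-[2,6-dihydroxy-4-(methoxymethoxy)-3-(3-methylbut-2-enyl)phenyl]-3-[4-(methoxymethoxy)phenyl]prop-2-en-1-one | O=C(/C=C/c1ccc(OCOC)cc1)c1c(O)cc(OCOC)c(CC=C(C)C)c1O
F6 | step 5 | (E)-1-[2,6-bis(tert-butyldimethylsilyloxy)-4-(methoxymethoxy)-3-(3-methylbut-2-enyl)phenyl]-3-[4-(methoxymethoxy)phenyl]prop-2-en-1-one | O=C(/C=C/c1ccc(OCOC)cc1)c1c(O[Si](C)(C)C(C)(C)C)cc(OCOC)c(CC=C(C)C)c1O[Si](C)(C)C(C)(C)C
F7 | step 5 | (E)-1-[2,6-bis(tert-butyldimethylsilyloxy)-3-{[(2S)-3,3-dimethyloxiran-2-yl]methyl}-4-(methoxymethoxy)phenyl]-3-[4-(methoxymethoxy)phenyl]prop-2-en-1-one | O=C(/C=C/c1ccc(OCOC)cc1)c1c(O[Si](C)(C)C(C)(C)C)cc(OCOC)c(C[C@@H]2OC2(C)C)c1O[Si](C)(C)C(C)(C)C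
F8 | step 5 | (E)-1-[3-{[(2S)-3,3-dimethyloxiran-2-yl]methyl}-2,6-dihydroxy-4-(methoxymethoxy)phenyl]-3-[4-(methoxymethoxy)phenyl]prop-2-en-1-one | O=C(/C=C/c1ccc(OCOC)cc1)c1c(O)cc(OCOC)c(C[C@@H]2OC2(C)C)c1O
F9 | step 5 | (E)-1-[(3S)-3,7-dihydroxy-5-(methoxymethoxy)-2,2-dimethylchroman-8-yl]-3-[4-(methoxymethoxy)phenyl]prop-2-en-1-one | CC1(C)Oc2c(c(OCOC)cc(O)c2C(=O)/C=C/c2ccc(OCOC)cc2)C[C@@H]1O
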